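The cyclohexene is numbered C1 (carries the acrylate arm C7=C8–C9), C2 (=CH), C3, C5, C6 (each CO2H) and C4 (catechol). The ring hides a meso unit: without aryl group, arm and C3 carboxyl, C1–C6 is cis-1,2-dihydrophthalic acid, whose diene is C1=C2–C3=C4. The route rests on one desymmetrising palladium-catalysed three-component coupling that bonds C4 to the aryl bromide and C1 to C7 of the danshensu alkenylboronate across the meso diene di-tert-butyl ester, fixing C4, C5 and C6 without closing a ring. The C3 carboxyl follows by a bis-vinylogous Mukaiyama reaction; tert-butyl esters and catechol acetonides fall in one acid step.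

Key step: step 9

Assumption: the sense of induction of the chiral phosphoramidite in step 9 cannot be predicted, so the ligand antipode that gives 15 is to be found by experiment; because 14 is a single enantiomer, the two ring antipodes are diastereomers and can be told apart and separated.

Shorthand in names: Ar = 2,2-dimethyl-1,3-benzodioxol-5-yl; R*O = the alkoxy residue of alcohol 11; ring atoms C1–C6 and arm atoms C7–C9 as numbered above.

Step 1
Reactants: 1 phthalic acid
Product: 2 trans-1,2-dihydrophthalic acid (racemic)
Conditions: sodium amalgam (Na/Hg, 3% Na), NaOAc buffer, AcOH, H2O, 0–10 °C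
Reagents that add atoms: none
Why: Dissolving-metal (Birch-type) reduction of the phthalate dianion in buffered water adds two hydrogens at the carboxyl-bearing carbons and should give the unconjugated 1,2-dihydro acid as its trans isomer, an established preparation.

Step 2
Reactants: 2 trans-1,2-dihydrophthalic acid
Product: 3 cis-1,2-dihydrophthalic anhydride (meso)
Conditions: Ac2O, 100 °C
Reagents that add atoms: none
Why: Cyclodehydration through the mixed anhydride, in which the allylic α-C–H epimerises by enolisation, should funnel the trans acid into the only isomer able to close a five-membered anhydride, the cis-fused one.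

Step 3
Reactants: 3 cis-1,2-dihydrophthalic anhydride
Product: 5 di-tert-butyl cis-cyclohexa-3,5-diene-1,2-dicarboxylate, via cis-1,2-dihydrophthalic acid 4 (not isolated)
Conditions: H2O, THF, rt, evaporate; then O-tert-butyl-N,N′-diisopropylisourea (excess), CH2Cl2, rt
Reagents that add atoms: water O; O-tert-butyl-N,N′-diisopropylisourea CC(C)NC(=NC(C)C)OC(C)(C)C
Why: Anhydride hydrolysis followed by isourea tert-butyl esterification (carboxylate attack on the protonated isourea) needs no base, so the acidic allylic α-hydrogens, the cis (meso) relationship and the unconjugated diene should survive.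

Step 4
Reactants: 6 4-bromocatechol
Product: 7 5-bromo-2,2-dimethyl-1,3-benzodioxole
Conditions: 2,2-dimethoxypropane, TsOH·H2O (cat.), toluene, reflux, MeOH removed over 4 Å molecular sieves
Reagents that add atoms: 2,2-dimethoxypropane COC(C)(C)OC
Why: Acid-catalysed transketalisation of the catechol, driven by removal of methanol, gives an acetonide that tolerates palladium, base, Lewis acid and chlorite and can later be removed by acid without hydrogenation of the dienoate.

Step 5
Reactants: 8 (R)-danshensu
Product: 10 (R)-3-(2,2-dimethyl-1,3-benzodioxol-5-yl)-2-hydroxypropanoic acid, via dioxolanone bis-acetonide 9 (not isolated)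
Conditions: 2,2-dimethoxypropane, TsOH·H2O (cat.), toluene, reflux (4 Å molecular sieves); then LiOH, THF/H2O, 0 °C; 1 M HCl to pH 3
Reagents that add atoms: 2,2-dimethoxypropane COC(C)(C)OC; lithium hydroxide [Li+].[OH-]
Why: The same transketalisation protects the catechol and ties the α-hydroxy acid up as a dioxolanone, and cold hydroxide then opens only this activated lactone (acyl substitution), leaving the aryl ketal and the stereocentre untouched.

Step 6
Reactants: 10 (R)-3-(2,2-dimethyl-1,3-benzodioxol-5-yl)-2-hydroxypropanoic acid
Product: 11 tert-butyl (R)-3-(2,2-dimethyl-1,3-benzodioxol-5-yl)-2-hydroxypropanoate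
Conditions: O-tert-butyl-N,N′-diisopropylisourea, CH2Cl2, rt
Reagents that add atoms: O-tert-butyl-N,N′-diisopropylisourea CC(C)NC(=NC(C)C)OC(C)(C)C
Why: In this isourea esterification only the carboxylic acid is acidic enough to protonate the reagent and take up the tert-butyl group, so the secondary alcohol stays free and the neutral medium preserves the α-stereocentre.

Step 7
Reactants: 11 tert-butyl (R)-3-(2,2-dimethyl-1,3-benzodioxol-5-yl)-2-hydroxypropanoate; 12 propiolic acid
Product: 13 tert-butyl (R)-3-(2,2-dimethyl-1,3-benzodioxol-5-yl)-2-(propioloyloxy)propanoate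
Conditions: DCC, DMAP (5 mol %), CH2Cl2, −20 to 0 °C
Reagents that add atoms: none
Why: Steglich esterification at low temperature acylates the secondary alcohol without touching the C–O bond of the stereocentre (retention) and keeps addition of DMAP to the alkyne in check.

Step 8
Reactants: 13 tert-butyl (R)-3-(2,2-dimethyl-1,3-benzodioxol-5-yl)-2-(propioloyloxy)propanoate
Product: 14 tert-butyl (R)-3-(2,2-dimethyl-1,3-benzodioxol-5-yl)-2-{[(E)-3-(4,4,5,5-tetramethyl-1,3,2-dioxaborolan-2-yl)acryloyl]oxy}propanoate
Conditions: B2pin2, CuCl (3 mol %), Xantphos (3 mol %), NaOt-Bu (6 mol %), MeOH (2 equiv), THF, rt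
Reagents that add atoms: bis(pinacolato)diboron CC1(C)OB(OC1(C)C)B1OC(C)(C)C(C)(C)O1
Why: In this copper-catalysed conjugate borylation (formal hydroboration) the boryl-copper species adds syn across the alkyne with boron at the β-carbon and methanol protonates the α-carbon, which places boron trans to the ester (E) with a regiochemistry that direct hydroboration of a propiolate with a borane would not secure.

Step 9
Reactants: 5 di-tert-butyl cis-cyclohexa-3,5-diene-1,2-dicarboxylate; 7 5-bromo-2,2-dimethyl-1,3-benzodioxole; 14 danshensu (E)-3-borylacrylate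
Product: 15 cis-1,4-aryl-alkenyl cyclohex-2-ene triester (C1 arm (E)-CH=CH–CO2R*, C2=C3, C4 Ar, C5 and C6 CO2t-Bu; arm and Ar cis to each other and trans to the cis ester pair)
Conditions: Pd2(dba)3 (2.5 mol %), BINOL N,N-bis(1-phenylethyl)phosphoramidite (6 mol %, diastereomer with both phenylethyl centres unlike the axis, enantiomer giving 15), KF, DMA, 50 °C; 5 in excess (2 equiv), 14 added slowly by syringe pump
Reagents that add atoms: none
Why: Proposed new method: oxidative addition of 7 to the zerovalent palladium–phosphoramidite complex gives an arylpalladium bromide that inserts one terminus of diene 5 by syn carbopalladation on the face opposite the two tert-butyl esters, putting aryl on C4 and a π-allylpalladium over C3–C2–C1 on the aryl face; fluoride-assisted transmetalation from 14 and reductive elimination at C1 then form C1–C7, so aryl and arm end up cis and no ring is closed. The closest known reaction type is the palladium-catalysed three-component 1,4-carbodifunctionalisation of 1,3-dienes with an aryl or alkenyl electrophile and an organoboron reagent (Heck insertion, then Suzuki–Miyaura-type capture of the π-allyl); new here are the meso cyclohexadiene diester and the enantioselective desymmetrisation. C4 is set by the ligand, which decides which enantiotopic diene terminus is arylated, together with the ester pair, which dictates the face; this choice also fixes the existing centres C5 and C6 in the absolute sense, and C1 follows from inner-sphere delivery on the palladium face but is erased in step 10. The step needs three-component coupling over direct aryl–alkenyl coupling (excess diene, slowly transmetalating pinacol boronate fed in slowly), 1,4- over 1,2-addition (C3 is shielded by the cis aryl group on the palladium face) and reductive elimination over β-hydride loss from C6 (bulky monodentate ligand, fluoride activation). Should the C2=C3 bond drift into conjugation with the arm under the basic conditions, the isomer remains usable, since step 10 converts both into the same trienol ether.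

Step 10
Reactants: 15 cis-1,4-aryl-alkenyl cyclohex-2-ene triester
Product: 17 C3-dimethoxymethyl dienoate (C1=C2 and (E)-C7=C8; CH(OMe)2 at C3 trans to Ar), via trimethylsilyl trienol ether 16 (not isolated)
Conditions: TMSOTf (1.2 equiv), Et3N (1.5 equiv), CH2Cl2, −78 to 0 °C; then HC(OMe)3, further TMSOTf (0.5 equiv), −78 °C; NaHCO3 quench
Reagents that add atoms: trimethyl orthoformate COC(OC)OC; trimethylsilyl triflate C[Si](C)(C)OS(=O)(=O)C(F)(F)F (its Me3Si group is carried by 16 only)
Why: Soft enolisation silylates the most Lewis-basic (conjugated, least hindered) ester carbonyl and removes the doubly allylic C1–H without a strong base that would endanger the α-acyloxy ester centre, and the resulting linear silyl trienol ether should attack the dimethoxycarbenium ion at its remote ε-carbon C3 (bis-vinylogous Mukaiyama reaction; attack at C1 would create a quaternary centre and C8 is shielded by the silyl ketene acetal) on the face opposite the adjacent C4 aryl group, which sets C3 and gives the E-dienoate from the s-trans C7–C8 conformer.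

Step 11
Reactants: 17 C3-dimethoxymethyl dienoate
Product: 19 C3-carboxylic acid (three tert-butyl esters and two acetonides intact), via C3-aldehyde 18 (not isolated)
Conditions: TsOH·H2O (10 mol %), acetone/H2O, 0 °C to rt, NaHCO3; then NaClO2, NaH2PO4, 2-methyl-2-butene, t-BuOH/H2O, 0 °C
Reagents that add atoms: water O; sodium chlorite [Na+].[O-]Cl=O
Why: Mild acetal hydrolysis followed at once by Pinnick oxidation converts the masked formyl group into the acid under weakly acidic, buffered conditions that tert-butyl esters, aryl ketals and the dienoate tolerate, and the short lifetime of the aldehyde should keep the C3 configuration (trans to aryl, also the expected thermodynamic one).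

Step 12
Reactants: 19 C3-carboxylic acid
Product: 20 target CNP0327643.1 ((3R,4S,5R,6R) ring in the numbering above, (R) side chain)
Conditions: TFA/H2O (9:1), 0 °C to rt
Reagents that add atoms: none
Why: Acidolysis cleaves the three tert-butyl esters by tert-butyl cation loss and hydrolyses both catechol acetonides in one operation, while the absence of base and of hydrogen leaves the vinylogously acidic C3–H, the acrylate ester linkage and both alkenes untouched.

Compound list
1 | phthalic acid | OC(=O)c1ccccc1C(=O)O | starting material
2 | trans-1,2-dihydrophthalic acid (trans-cyclohexa-3,5-diene-1,2-dicarboxylic acid; racemic, one enantiomer drawn) | C1=CC=C[C@@H](C(=O)O)[C@@H]1C(=O)O | intermediate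
3 | cis-1,2-dihydrophthalic anhydride (meso) | C1=CC=C[C@H]2C(=O)OC(=O)[C@@H]12 | intermediate
4 | cis-1,2-dihydrophthalic acid (meso; not isolated) | C1=CC=C[C@@H](C(=O)O)[C@H]1C(=O)O | intermediate
5 | di-tert-butyl cis-cyclohexa-3,5-diene-1,2-dicarboxylate (meso) | C1=CC=C[C@@H](C(=O)OC(C)(C)C)[C@H]1C(=O)OC(C)(C)C | intermediate
6 | 4-bromocatechol | Oc1ccc(Br)cc1O | starting material
7 | 5-bromo-2,2-dimethyl-1,3-benzodioxole | CC1(C)Oc2ccc(Br)cc2O1 | intermediate
8 | (R)-danshensu | O[C@H](Cc1ccc(O)c(O)c1)C(=O)O | starting material
9 | (R)-5-[(2,2-dimethyl-1,3-benzodioxol-5-yl)methyl]-2,2-dimethyl-1,3-dioxolan-4-one (not isolated) | CC1(C)O[C@H](Cc2ccc3OC(C)(C)Oc3c2)C(=O)O1 | intermediate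
10 | (R)-3-(2,2-dimethyl-1,3-benzodioxol-5-yl)-2-hydroxypropanoic acid | O[C@H](Cc1ccc2OC(C)(C)Oc2c1)C(=O)O | intermediate
11 | tert-butyl (R)-3-(2,2-dimethyl-1,3-benzodioxol-5-yl)-2-hydroxypropanoate | O[C@H](Cc1ccc2OC(C)(C)Oc2c1)C(=O)OC(C)(C)C | intermediate
12 | propiolic acid | C#CC(=O)O | starting material
13 | tert-butyl (R)-3-(2,2-dimethyl-1,3-benzodioxol-5-yl)-2-(propioloyloxy)propanoate | C#CC(=O)O[C@H](Cc1ccc2OC(C)(C)Oc2c1)C(=O)OC(C)(C)C | intermediate
14 | tert-butyl (R)-3-(2,2-dimethyl-1,3-benzodioxol-5-yl)-2-{[(E)-3-(4,4,5,5-tetramethyl-1,3,2-dioxaborolan-2-yl)acryloyl]oxy}propanoate | CC1(C)OB(/C=C/C(=O)O[C@H](Cc2ccc3OC(C)(C)Oc3c2)C(=O)OC(C)(C)C)OC1(C)C | intermediate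
15 | cis-1,4-aryl-alkenyl cyclohex-2-ene triester: C1 arm (E)-CH=CH–CO2R*, C2=C3, C4 Ar, C5/C6 CO2t-Bu; arm and Ar cis, both trans to the cis ester pair | O=C(/C=C/[C@@H]1C=C[C@H](c2ccc3OC(C)(C)Oc3c2)[C@@H](C(=O)OC(C)(C)C)[C@H]1C(=O)OC(C)(C)C)O[C@H](Cc1ccc2OC(C)(C)Oc2c1)C(=O)OC(C)(C)C | intermediate
16 | trimethylsilyl trienol ether C3=C2–C1=C7–C8=C9(OSiMe3)(OR*); geometry at C1=C7 and C8=C9 unassigned and of no consequence (not isolated) | C[Si](C)(C)OC(=CC=C1C=C[C@H](c2ccc3OC(C)(C)Oc3c2)[C@@H](C(=O)OC(C)(C)C)[C@H]1C(=O)OC(C)(C)C)O[C@H](Cc1ccc2OC(C)(C)Oc2c1)C(=O)OC(C)(C)C | intermediate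
17 | C3-dimethoxymethyl dienoate: C1=C2, (E)-C7=C8, CH(OMe)2 at C3 trans to Ar at C4 | O=C(/C=C/C1=C[C@@H](C(OC)OC)[C@H](c2ccc3OC(C)(C)Oc3c2)[C@@H](C(=O)OC(C)(C)C)[C@H]1C(=O)OC(C)(C)C)O[C@H](Cc1ccc2OC(C)(C)Oc2c1)C(=O)OC(C)(C)C | intermediate
18 | C3-aldehyde (not isolated) | O=C(/C=C/C1=C[C@@H](C=O)[C@H](c2ccc3OC(C)(C)Oc3c2)[C@@H](C(=O)OC(C)(C)C)[C@H]1C(=O)OC(C)(C)C)O[C@H](Cc1ccc2OC(C)(C)Oc2c1)C(=O)OC(C)(C)C | intermediate
19 | C3-carboxylic acid with tert-butyl esters at C5, C6 and the danshensu carboxyl and both catechol acetonides | O=C(/C=C/C1=C[C@@H](C(=O)O)[C@H](c2ccc3OC(C)(C)Oc3c2)[C@@H](C(=O)OC(C)(C)C)[C@H]1C(=O)OC(C)(C)C)O[C@H](Cc1ccc2OC(C)(C)Oc2c1)C(=O)OC(C)(C)C | intermediate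
20 | CNP0327643.1 | O=C(/C=C/C1=C[C@@H](C(=O)O)[C@H](c2ccc(O)c(O)c2)[C@@H](C(=O)O)[C@H]1C(=O)O)O[C@H](Cc1ccc(O)c(O)c1)C(=O)O | target

Total step count: 12. Longest linear sequence: 8 steps (8 → 10 → 11 → 13 → 14 → 15 → 17 → 19 → 20; steps 5–12).

Steps most likely to fail

Step 9. The arylpalladium species may couple directly with the boronate, the π-allyl intermediate may lose the C6 hydrogen and aromatise, the acrylate of 14 may undergo Heck insertion, or the ligand may discriminate poorly between the two diene termini. The fallback gives up catalyst control and reverses the roles of the partners, using the known ligand-free three-component 1,4-alkenyl-arylation of 1,3-dienes with an alkenyl halide and an arylboronic acid. It sets out from 5, 7, 11 and 12 and returns at 15. Bromide 7 would be converted (n-BuLi, B(Oi-Pr)3, THF, −78 °C, aqueous NH4Cl) into (2,2-dimethyl-1,3-benzodioxol-5-yl)boronic acid F1. Propiolic acid 12 heated with aqueous HI should give, under thermodynamic control, (E)-3-iodoacrylic acid F2, which would be esterified with 11 (DCC, DMAP) to tert-butyl (R)-3-(2,2-dimethyl-1,3-benzodioxol-5-yl)-2-{[(E)-3-iodoacryloyl]oxy}propanoate F3. Diene 5, F3 and F1 would then be combined with Pd2(dba)3 and KF in DMA. The alkenylpalladium species should add to either diene terminus anti to the esters and the aryl group be delivered 1,4 on the same face, so that 15 forms together with the ring-antipodal diastereomer of 15 F4. Because the danshensu centre makes the two diastereomeric, they would be separated by chromatography and 15 carried on.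

Step 10. Enolisation may occur at the danshensu α-carbon with loss of configuration, the electrophile may attack C8 or C1 instead of C3, or the face selectivity at C3 may be poor. The fallback is a Lewis-acid-promoted carbonyl-ene reaction that needs no enol ether; it sets out from 15 and returns at 19. With paraformaldehyde and Me2AlCl in CH2Cl2 (−78 to 0 °C), formaldehyde should bond to C3 of the C2=C3 alkene while the doubly allylic C1–H is transferred suprafacially. Since that hydrogen lies on the face opposite aryl and arm, the new carbon should arrive trans to the aryl group and the alkene should move to C1=C2, giving the C3-hydroxymethyl dienoate F5. Buffered oxidation (TEMPO cat., NaOCl cat., NaClO2, MeCN/phosphate buffer pH 6.7) would take F5 through aldehyde 18 to acid 19.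

Step 11. During acetal hydrolysis the liberated aldehyde may enolise towards C3, causing epimerisation or migration of the C1=C2 bond into conjugation with the formyl group. The fallback avoids a free aldehyde by oxidising the acetal carbon directly; it sets out from 17 and returns at 19. Treatment of 17 with KHSO5 (as its triple salt 2KHSO5·KHSO4·K2SO4) on wet alumina, a known oxidation of dimethyl acetals to methyl esters, should give the C3-methyl ester F6. Me3SnOH in 1,2-dichloroethane at 70 °C would then cleave this methyl ester selectively beside the tert-butyl esters and the secondary acrylate ester, giving 19.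

Further compounds
F1 | step 9 | (2,2-dimethyl-1,3-benzodioxol-5-yl)boronic acid | CC1(C)Oc2ccc(B(O)O)cc2O1
F2 | step 9 | (E)-3-iodoacrylic acid | OC(=O)/C=C/I
F3 | step 9 | tert-butyl (R)-3-(2,2-dimethyl-1,3-benzodioxol-5-yl)-2-{[(E)-3-iodoacryloyl]oxy}propanoate | I/C=C/C(=O)O[C@H](Cc1ccc2OC(C)(C)Oc2c1)C(=O)OC(C)(C)C
F4 | step 9 | ring-antipodal diastereomer of 15 | O=C(/C=C/[C@H]1C=C[C@@H](c2ccc3OC(C)(C)Oc3c2)[C@H](C(=O)OC(C)(C)C)[C@@H]1C(=O)OC(C)(C)C)O[C@H](Cc1ccc2OC(C)(C)Oc2c1)C(=O)OC(C)(C)C
F5 | step 10 | C3-hydroxymethyl dienoate | O=C(/C=C/C1=C[C@@H](CO)[C@H](c2ccc3OC(C)(C)Oc3c2)[C@@H](C(=O)OC(C)(C)C)[C@H]1C(=O)OC(C)(C)C)O[C@H](Cc1ccc2OC(C)(C)Oc2c1)C(=O)OC(C)(C)C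
F6 | step 11 | C3-methyl ester | O=C(/C=C/C1=C[C@@H](C(=O)OC)[C@H](c2ccc3OC(C)(C)Oc3c2)[C@@H](C(=O)OC(C)(C)C)[C@H]1C(=O)OC(C)(C)C)O[C@H](Cc1ccc2OC(C)(C)Oc2c1)C(=O)OC(C)(C)C
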